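The synthesis rests on cutting the bond between C5' of ring B and the vinylic CH of the fused 2,2-dimethylpyran (ring D), paired with the C8–quaternary carbon bond on ring A. One thermal operation makes both from flavonol 9, an isomer of the product that carries a 1,1-dimethylpropargyl ether on O4' and a prenyl ether on O7. The step exploits two ortho relationships: C3' beside O4' is blocked by its hydroxyl, so the alkyne terminus can only reach C5', and O7 hands the prenyl group, inverted, to C8. Flavonol 9 arises from two small arenes by Claisen–Schmidt condensation and Algar–Flynn–Oyamada oxidation. Chelation-directed loss of the 5-O-methyl group ends the route.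

Key step: step 5

Remark: broussonol A has no stereocentre, so the route has no configuration to set. Flavonoid numbering is used: ring A C5–C8, ring C O1–C4, ring B C1'–C6', ring D the dimethylpyran.

Step 1
Reactants: 1 2',4'-dihydroxy-6'-methoxyacetophenone; 2 prenyl bromide
Product: 3 2'-hydroxy-6'-methoxy-4'-(prenyloxy)acetophenone
Conditions: K2CO3 (1.2 equiv), acetone, reflux, 8 h
Reagents that add atoms: prenyl bromide (compound 2), CC(C)=CCBr
Why: Williamson ether synthesis, in which the 2-hydroxyl is locked in a hydrogen bond to the acetyl group, so the weak base ionises only the free and more acidic 4-hydroxyl, which displaces bromide from the primary allylic halide at oxygen.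

Step 2
Reactants: 4 3,4-dihydroxybenzaldehyde; 5 3-chloro-3-methylbut-1-yne
Product: 6 3-hydroxy-4-(2-methylbut-3-yn-2-yloxy)benzaldehyde
Conditions: K2CO3 (1.1 equiv), KI (0.1 equiv), DMF, N2, 65 °C, 16 h
Reagents that add atoms: 3-chloro-3-methylbut-1-yne (compound 5), C#CC(C)(C)Cl
Why: Williamson-type O-alkylation with a tertiary propargylic chloride, in which the 4-hydroxyl para to the formyl group is much the more acidic, so about one equivalent of base gives its phenoxide alone, and this captures the electrophile formed from 5 while the 3-hydroxyl stays free.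

Step 3
Reactants: 3 2'-hydroxy-6'-methoxy-4'-(prenyloxy)acetophenone; 6 3-hydroxy-4-(2-methylbut-3-yn-2-yloxy)benzaldehyde
Product: 7 (E)-2',3-dihydroxy-6'-methoxy-4-(2-methylbut-3-yn-2-yloxy)-4'-(prenyloxy)chalcone
Conditions: KOH (50% aq, 10 equiv), EtOH, rt, 48 h; then 1 M HCl to pH 4
Reagents that add atoms: none
Why: Claisen–Schmidt condensation, in which the enolate of methyl ketone 3 adds to the non-enolisable aldehyde 6 and E1cB loss of water gives the thermodynamically preferred E-enone, the meta-phenoxide of 6 not being conjugated with the formyl group and both ethers being inert to hydroxide.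

Step 4
Reactants: 7 (E)-2',3-dihydroxy-6'-methoxy-4-(2-methylbut-3-yn-2-yloxy)-4'-(prenyloxy)chalcone
Product: 9 3,3'-dihydroxy-5-methoxy-4'-(2-methylbut-3-yn-2-yloxy)-7-(prenyloxy)flavone, via trans-dihydroflavonol 8 (not isolated)
Conditions: 30% H2O2 (5 equiv), 2 M NaOH aq, MeOH, 0 °C to rt, 12 h; then 1 M HCl
Reagents that add atoms: hydrogen peroxide, OO
Why: Algar–Flynn–Oyamada reaction, in which the 2'-phenoxide closes on Cβ while Cα takes up oxygen to give trans-dihydroflavonol 8, whose two stereocentres are erased when more peroxide dehydrogenates it to the flavonol, and the nucleophilic oxidant leaves the electron-rich prenyl alkene and the alkyne untouched.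

Step 5
Reactants: 9 3,3'-dihydroxy-5-methoxy-4'-(2-methylbut-3-yn-2-yloxy)-7-(prenyloxy)flavone
Product: 13 5-O-methylbroussonol A, via allenyl catechol 10 (not isolated), via o-quinone methide 11 (not isolated), via chromene prenyl ether 12 (not isolated)
Conditions: PhNEt2 (degassed, 0.05 M), Ar, sealed tube, 150 °C, 1 h, then 200 °C, 2 h
Reagents that add atoms: none
Why: Two aromatic Claisen rearrangements, each a known reaction type for aryl 1,1-dimethylpropargyl ethers and for flavonoid 7-O-prenyl ethers, are run in one flask. At 150 °C the propargyl ether on O4' undergoes a [3,3]-sigmatropic shift that bonds the alkyne terminus to C5'; enolisation gives allenyl catechol 10, a 1,5-hydrogen shift from the O4' hydroxyl to the central allene carbon gives the Z-configured o-quinone methide 11, and oxa-6π electrocyclisation restores the O4'–CMe2 bond to give chromene 12. Ring D is therefore closed in the net sense of a 6-endo hydroarylation of the alkyne, the C5'–CH bond being the only skeletal bond that 12 has and 9 lacks, with the electrocyclisation as the actual ring-forming event. At 200 °C the prenyl ether on O7 rearranges through a six-membered chair-like transition state with allyl inversion, which sets the quaternary carbon of the 1,1-dimethylallyl group on C8, and tautomerisation frees the 7-hydroxyl. No stereocentre is formed. The selectivities needed are C5' over C3', secured by the hydroxyl that blocks C3', and C8 over C6, secured by the higher double-bond character of C7–C8 in the benzopyranone (the dienone from attack at C8 keeps the O1–C8a=C4a–C4=O vinylogous ester), by the 5-methoxy group that crowds C6 and by the blocked para position C4a that rules out a Cope relay, while the basic solvent suppresses acid-induced addition of the new phenol to the vinyl group.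

Step 6
Reactants: 13 5-O-methylbroussonol A
Product: 14 broussonol A
Conditions: MgI2 (anhydrous, 6 equiv), THF, reflux, 12 h; aqueous work-up
Reagents that add atoms: none
Why: Chelation-directed ether cleavage, in which magnesium bound between the C4 carbonyl and O5 turns only the peri methyl ether into a leaving group for SN2 attack of iodide on the methyl carbon, under conditions mild enough for the chromene and for a free phenol that stands next to a C-allyl group.

Compound list
1 | 1-(2,4-dihydroxy-6-methoxyphenyl)ethanone | CC(=O)c1c(O)cc(O)cc1OC | starting material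
2 | 1-bromo-3-methylbut-2-ene (prenyl bromide) | CC(C)=CCBr | starting material
3 | 1-[2-hydroxy-6-methoxy-4-(3-methylbut-2-enyloxy)phenyl]ethanone | CC(=O)c1c(O)cc(OCC=C(C)C)cc1OC | intermediate
4 | 3,4-dihydroxybenzaldehyde | O=Cc1ccc(O)c(O)c1 | starting material
5 | 3-chloro-3-methylbut-1-yne | C#CC(C)(C)Cl | starting material
6 | 3-hydroxy-4-(2-methylbut-3-yn-2-yloxy)benzaldehyde | O=Cc1ccc(OC(C)(C)C#C)c(O)c1 | intermediate
7 | (E)-1-[2-hydroxy-6-methoxy-4-(3-methylbut-2-enyloxy)phenyl]-3-[3-hydroxy-4-(2-methylbut-3-yn-2-yloxy)phenyl]prop-2-en-1-one | COc1cc(OCC=C(C)C)cc(O)c1C(=O)/C=C/c1ccc(OC(C)(C)C#C)c(O)c1 | intermediate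
8 | racemic trans-(2R*,3R*)-3-hydroxy-2-[3-hydroxy-4-(2-methylbut-3-yn-2-yloxy)phenyl]-5-methoxy-7-(3-methylbut-2-enyloxy)chroman-4-one, one enantiomer drawn | C#CC(C)(C)Oc1ccc(cc1O)[C@@H]2[C@H](C(=O)c3c(cc(cc3O2)OCC=C(C)C)OC)O | intermediate
9 | 3-hydroxy-2-[3-hydroxy-4-(2-methylbut-3-yn-2-yloxy)phenyl]-5-methoxy-7-(3-methylbut-2-enyloxy)chromen-4-one | COc1cc(OCC=C(C)C)cc2oc(-c3ccc(OC(C)(C)C#C)c(O)c3)c(O)c(=O)c12 | intermediate
10 | 2-[3,4-dihydroxy-5-(3-methylbuta-1,2-dienyl)phenyl]-3-hydroxy-5-methoxy-7-(3-methylbut-2-enyloxy)chromen-4-one | COc1cc(OCC=C(C)C)cc2oc(-c3cc(O)c(O)c(C=C=C(C)C)c3)c(O)c(=O)c12 | intermediate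
11 | o-quinone methide of ring B: C4'=O, exocyclic C5'=CH–CH=CMe2 with Z geometry (chain cis to the carbonyl), 3'-hydroxyl kept, rings A and C as in 9 | COc1cc(OCC=C(C)C)cc2oc(C3=C/C(=C/C=C(C)C)C(=O)C(O)=C3)c(O)c(=O)c12 | intermediate
12 | 3-hydroxy-2-(8-hydroxy-2,2-dimethyl-2H-chromen-6-yl)-5-methoxy-7-(3-methylbut-2-enyloxy)chromen-4-one | COc1cc(OCC=C(C)C)cc2oc(-c3cc(O)c4c(c3)C=CC(C)(C)O4)c(O)c(=O)c12 | intermediate
13 | 3,7-dihydroxy-2-(8-hydroxy-2,2-dimethyl-2H-chromen-6-yl)-5-methoxy-8-(2-methylbut-3-en-2-yl)chromen-4-one (5-O-methylbroussonol A) | C=CC(C)(C)c1c(O)cc(OC)c2c(=O)c(O)c(-c3cc(O)c4c(c3)C=CC(C)(C)O4)oc12 | intermediate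
14 | broussonol A, 3,5,7-trihydroxy-2-(8-hydroxy-2,2-dimethyl-2H-chromen-6-yl)-8-(2-methylbut-3-en-2-yl)chromen-4-one | C=CC(C)(C)c1c(O)cc(O)c2c(=O)c(O)c(-c3cc(O)c4c(c3)C=CC(C)(C)O4)oc12 | target

Total step count: 6. Longest linear sequence: 5 (steps 1, 3, 4, 5, 6).

Steps most likely to fail

Step 5. Three things may go wrong:
- The prenyl group may migrate to C6 in competition with C8.
- It may be lost by retro-ene fragmentation before it migrates.
- At 200 °C the new phenol may isomerise further by the abnormal Claisen pathway or add to the vinyl group.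

The fallback uncouples the two rearrangements. It sets out from 3 and comes back at 13. Acetophenone 3 is heated alone (PhNEt2, 190 °C). Here the hydrogen-bonded 2-hydroxyl makes the C3–C4 bond the more olefinic one and steers the prenyl group to C3, giving 3-(1,1-dimethylallyl)-2,4-dihydroxy-6-methoxyacetophenone F1. Claisen–Schmidt condensation with aldehyde 6 (concentrated KOH, EtOH) should give the C-alkylated chalcone F2. Algar–Flynn–Oyamada oxidation should then give the 8-(1,1-dimethylallyl)flavonol propargyl ether F3. Only the propargyl ether then has to rearrange. This needs no more than about 140 °C (xylene or DMF) and closes ring D through the same C5'–CH bond to give 13.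

Step 4. A 6'-alkoxy group favours five-membered closure of the phenoxide at Cα over six-membered closure at Cβ. The free ring B phenol may also suffer oxidative wear.

The fallback separates epoxidation from ring closure. It sets out from 7 and comes back at 8.
- Both phenols of 7 are protected (NaH, MOMCl, DMF, 0 °C) to give the bis(methoxymethyl) chalcone F4.
- Weitz–Scheffer epoxidation (H2O2, NaOH, MeOH/THF) gives the racemic trans-epoxy ketone F5, with no phenoxide present to interfere.
- Dilute HCl in MeOH at 40 °C removes both acetals, and under acid the freed 2'-hydroxyl opens the epoxide at the benzylic Cβ to give dihydroflavonol 8.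
- Cold alkaline H2O2 then dehydrogenates 8 to 9.

Step 6. Lewis acid or traces of HI may induce addition of the 7-hydroxyl to the vinyl group or attack the chromene double bond. Cleavage may also be sluggish because magnesium is tied up by the 3-hydroxy-4-keto chelate.

The fallback masks the phenols first. It sets out from 13 and comes back at 14. Acetylation (Ac2O, pyridine) gives the 3,7,3'-triacetate F6, which has neither a nucleophilic 7-hydroxyl nor a competing chelate site. BCl3 (CH2Cl2, −78 to 0 °C) then binds only between C4=O and O5 and removes the methyl group to give the 5-hydroxy triacetate F7. K2CO3 in MeOH at rt removes the acetates to give 14.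

Further compounds
F1 | step 5 | 1-[2,4-dihydroxy-6-methoxy-3-(2-methylbut-3-en-2-yl)phenyl]ethanone | CC(=O)c1c(O)c(C(C)(C)C=C)c(O)cc1OC
F2 | step 5 | (E)-1-[2,4-dihydroxy-6-methoxy-3-(2-methylbut-3-en-2-yl)phenyl]-3-[3-hydroxy-4-(2-methylbut-3-yn-2-yloxy)phenyl]prop-2-en-1-one | COc1cc(O)c(C(C)(C)C=C)c(O)c1C(=O)/C=C/c1ccc(OC(C)(C)C#C)c(O)c1
F3 | step 5 | 3,7-dihydroxy-2-[3-hydroxy-4-(2-methylbut-3-yn-2-yloxy)phenyl]-5-methoxy-8-(2-methylbut-3-en-2-yl)chromen-4-one | C=CC(C)(C)c1c(O)cc(OC)c2c(=O)c(O)c(-c3ccc(OC(C)(C)C#C)c(O)c3)oc12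
F4 | step 4 | (E)-1-[2-methoxy-6-(methoxymethoxy)-4-(3-methylbut-2-enyloxy)phenyl]-3-[3-(methoxymethoxy)-4-(2-methylbut-3-yn-2-yloxy)phenyl]prop-2-en-1-one | COCOc1cc(OCC=C(C)C)cc(OC)c1C(=O)/C=C/c1ccc(OC(C)(C)C#C)c(OCOC)c1
F5 | step 4 | racemic trans-α,β-epoxy ketone of F4, one enantiomer drawn | COCOc1cc(OCC=C(C)C)cc(OC)c1C(=O)[C@@H]2[C@H](O2)c1ccc(OC(C)(C)C#C)c(OCOC)c1
F6 | step 6 | 3,7,3'-tri-O-acetyl-5-O-methylbroussonol A | C=CC(C)(C)c1c(OC(C)=O)cc(OC)c2c(=O)c(OC(C)=O)c(-c3cc(OC(C)=O)c4c(c3)C=CC(C)(C)O4)oc12
F7 | step 6 | 3,7,3'-tri-O-acetylbroussonol A | C=CC(C)(C)c1c(OC(C)=O)cc(O)c2c(=O)c(OC(C)=O)c(-c3cc(OC(C)=O)c4c(c3)C=CC(C)(C)O4)oc12
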